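The numbering is that of daucane: cyclopentane C1–C5, seven-membered ring C1, C5–C10. The plan rests on undoing the C1–C5 bond and rejoining C5 to C10. This turns the hydroazulene into a cyclohexane (C5–C10) bearing an isopropenyl carbinol at C10 and an ethynyl group at C5. Forward, one gold-catalysed enyne cyclisation/pinacol shift forms C2–C3 and moves C5 from C10 to C1. That widens the six-membered ring to the seven-membered ring, closes the cyclopentene, sets quaternary C1 and leaves a C10 ketone plus a C4 iodide. It exploits the oxygenated C10 next to quaternary C1 at the ring fusion. (R)-5-Methylcyclohexenone supplies all chirality.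

Key step: step 6

Assumption: (R)-5-methylcyclohex-2-en-1-one (1) is taken as a purchasable chiral-pool ketone (otherwise three routine steps from (R)-pulegone); atom numbers are daucane numbers throughout, β is the face of the C1 methyl group and α the opposite face.

Step 1
Reactants: 1 (R)-5-methylcyclohex-2-en-1-one
Product: 2 (R)-2-iodo-5-methylcyclohex-2-en-1-one
Conditions: I2, K2CO3, DMAP (cat.), THF/H2O, rt
Reagents that add atoms: iodine, II
Why: α-Iodination of the enone by amine addition, iodination and elimination (Baylis–Hillman-type activation) touches only C5 and leaves the remote C8 stereocentre alone.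

Step 2
Reactants: 2 (R)-2-iodo-5-methylcyclohex-2-en-1-one; 3 ethynyltrimethylsilane
Product: 4 (R)-5-methyl-2-[(trimethylsilyl)ethynyl]cyclohex-2-en-1-one
Conditions: PdCl2(PPh3)2 (cat.), CuI (cat.), Et3N, THF, 0 °C to rt
Reagents that add atoms: ethynyltrimethylsilane (3), C#C[Si](C)(C)C
Why: Sonogashira coupling of an α-iodoenone is fast at or below room temperature, and the silyl cap keeps the alkyne inert in the next two steps.

Step 3
Reactants: 4 (R)-5-methyl-2-[(trimethylsilyl)ethynyl]cyclohex-2-en-1-one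
Product: 6 (2R,3R,5R)-3-hydroxy-5-methyl-2-[(trimethylsilyl)ethynyl]cyclohexan-1-one, via β-boryl ketone 5 (not isolated)
Conditions: B2pin2, CuCl (cat.), DPEphos (cat.), NaOtBu (cat.), MeOH, THF, 0 °C; then H2O2, pH 7 phosphate buffer, 0 °C
Reagents that add atoms: bis(pinacolato)diboron, CC1(C)OB(OC1(C)C)B1OC(C)(C)C(C)(C)O1; hydrogen peroxide, OO
Why: Copper-catalysed conjugate borylation delivers boron axially to C6 anti to the C8 methyl group, kinetic axial protonation at C5 anti to the axial boryl group should leave the alkynyl group equatorial and cis to boron, and the buffered peroxide oxidation replaces boron by oxygen with retention.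

Step 4
Reactants: 6 (2R,3R,5R)-3-hydroxy-5-methyl-2-[(trimethylsilyl)ethynyl]cyclohexan-1-one; 7 isopropenylmagnesium bromide
Product: 9 (1S,2R,3R,5R)-2-ethynyl-5-methyl-1-(prop-1-en-2-yl)cyclohexane-1,3-diol, via silylalkyne diol 8 (not isolated)
Conditions: 7 (excess), LaCl3·2LiCl, THF, −78 to −20 °C; aq. NH4Cl; then K2CO3, MeOH, rt
Reagents that add atoms: isopropenylmagnesium bromide (7), CC(=C)[Mg]Br
Why: In this chelation-controlled Grignard 1,2-addition the axial C6 alkoxide binds the C10 carbonyl and blocks axial attack, so the isopropenyl group should enter equatorially (C10–OH axial, syn to O-6 and cis to the alkynyl group), and methanolysis then frees the terminal alkyne.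

Step 5
Reactants: 9 (1S,2R,3R,5R)-2-ethynyl-5-methyl-1-(prop-1-en-2-yl)cyclohexane-1,3-diol
Product: 10 cyclic diisopropylsilylene of 9 (2,4-dioxa-3-silabicyclo[3.3.1]nonane; stereocentres as in 9)
Conditions: iPr2Si(OTf)2, 2,6-lutidine, CH2Cl2, 0 °C
Reagents that add atoms: diisopropylsilyl bis(trifluoromethanesulfonate), CC(C)[Si](OS(=O)(=O)C(F)(F)F)(OS(=O)(=O)C(F)(F)F)C(C)C
Why: Silylene protection of the syn-1,3-diaxial diol closes an unstrained six-membered ring that masks both hydroxyl groups, locks the chair with both enyne arms equatorial and makes O-10 the silyl ether that the pinacol step needs.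

Step 6
Reactants: 10 cyclic diisopropylsilylene of 9
Product: 12 (3aS,4R,6R,8aR)-4-hydroxy-3-iodo-6,8a-dimethyl-3a,4,5,6,7,8a-hexahydroazulen-8(1H)-one, via N-silylsuccinimide ether 11 (not isolated)
Conditions: (Ph3P)AuNTf2 (5 mol%), NIS, CH2Cl2, −20 °C to rt, dark; then HF·pyridine, THF, 0 °C
Reagents that add atoms: N-iodosuccinimide, O=C1CCC(=O)N1I
Why: Monovalent gold binds the terminal alkyne and the CH2 terminus of the isopropenyl group (C2) attacks C3 in a 6-endo-dig closure, which gives a transient cyclohexenyl cation centred on C1 and a vinyl–gold bond at C4. Pushed by the silyloxy oxygen on C10, the C10–C5 bond then shifts to C1 (pinacol-type 1,2-shift): the transient ring contracts to the cyclopentene C1–C5, and the carbocycle C5–C10 takes up C1 and becomes the seven-membered ring with its ketone at C10. NIS turns the C4–Au bond into the C4–I bond, its succinimide anion carries the silicon off O-10, and HF·pyridine then frees the C6 hydroxyl group. The closest known reaction type is the gold-catalysed carbocyclisation/pinacol cascade of 3-silyloxy-1,5-enynes run with iododeauration. C1 is the only new stereocentre and is set by the substrate, because the two enyne arms sit trans-diequatorial on the silylene-locked chair and C5 migrates with retention across the face on which it already lies, so that the C1 methyl group ends cis to H-5 (cis ring fusion). The step needs migration of C5 instead of C9 and attack of carbon instead of oxygen on the alkyne: the C10–C5 bond overlaps with the empty orbital at C1 whereas C10–C9 lies in its nodal plane, both oxygens are tied up in the silylene ring, and a silver-free catalyst keeps the terminal alkyne from being iodinated first.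

Step 7
Reactants: 12 hydroxy iodo ketone; 13 4-acetoxybenzoic acid
Product: 14 (3aS,4R,6R,8aR)-3-iodo-6,8a-dimethyl-8-oxo-1,3a,4,5,6,7,8,8a-octahydroazulen-4-yl 4-acetoxybenzoate
Conditions: EDC·HCl, DMAP, CH2Cl2, 0 °C to rt
Reagents that add atoms: 4-acetoxybenzoic acid (13), CC(=O)Oc1ccc(cc1)C(=O)O
Why: Steglich esterification acylates the only free hydroxyl group (a transannular hemiketal with C10 would reopen under the conditions) and touches no stereocentre.

Step 8
Reactants: 14 iodo keto ester; 15 isopropylzinc bromide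
Product: 16 (3aS,4R,6R,8aR)-3-isopropyl-6,8a-dimethyl-8-oxo-1,3a,4,5,6,7,8,8a-octahydroazulen-4-yl 4-acetoxybenzoate
Conditions: 15, Pd(OAc)2 (cat.), CPhos (cat.), THF/toluene, 0 °C to rt
Reagents that add atoms: isopropylzinc bromide (15), CC(C)[Zn]Br
Why: Negishi coupling of the cyclopentenyl iodide tolerates the ketone and both esters, and the bulky biaryl phosphine speeds reductive elimination so that isopropyl is transferred without isomerisation to n-propyl.

Step 9
Reactants: 16 isopropyl cyclopentene keto ester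
Product: 18 (3S,3aS,4R,6R,8aR)-3-hydroxy-3-isopropyl-6,8a-dimethyl-8-oxodecahydroazulen-4-yl 4-acetoxybenzoate, via tertiary hydroperoxide 17 (not isolated)
Conditions: Mn(dpm)3 (cat.), PhSiH3, O2 (1 atm), iPrOH/CH2Cl2, 0 °C to rt; then PPh3
Reagents that add atoms: dioxygen, O=O
Why: Mukaiyama hydration puts hydrogen on C3 (Markovnikov) and the planar tertiary C4 radical should take up O2 from the convex β face, syn to H-5 and away from C6 and its aroyloxy group, so that the C4 hydroxyl group ends β and the isopropyl group α.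

Step 10
Reactants: 18 hydroxy keto ester
Product: 19 (3S,3aS,4R,8aR)-3-hydroxy-3-isopropyl-6,8a-dimethyl-8-oxo-1,2,3,3a,4,5,8,8a-octahydroazulen-4-yl 4-acetoxybenzoate
Conditions: IBX, DMSO, 70 °C
Reagents that add atoms: none
Why: IBX dehydrogenation can enolise the C10 ketone only towards C9 because C1 is quaternary, so the conjugated C8=C9 bond forms and the spent C8 stereocentre is erased.

Step 11
Reactants: 19 enone
Product: 20 (3S,3aS,4R,8R,8aR)-3,8-dihydroxy-3-isopropyl-6,8a-dimethyl-1,2,3,3a,4,5,8,8a-octahydroazulen-4-yl 4-acetoxybenzoate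
Conditions: (S)-2-methyl-CBS-oxazaborolidine (cat.), BH3·SMe2, THF, −30 °C; MeOH quench
Reagents that add atoms: none
Why: Corey–Bakshi–Shibata reduction is a clean 1,2-reduction under reagent control in which the quaternary C1 flank acts as the large and the C9 vinyl flank as the small group, which should deliver hydride to the α face and give the (10R)-β-alcohol.

Step 12
Reactants: 20 allylic alcohol; 21 isovaleric anhydride
Product: 22 (3S,3aS,4R,8R,8aR)-3-hydroxy-3-isopropyl-6,8a-dimethyl-8-[(3-methylbutanoyl)oxy]-1,2,3,3a,4,5,8,8a-octahydroazulen-4-yl 4-acetoxybenzoate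
Conditions: 21, DMAP, Et3N, CH2Cl2, rt
Reagents that add atoms: isovaleric anhydride (21), CC(C)CC(=O)OC(=O)CC(C)C
Why: DMAP-catalysed acylation esterifies the secondary allylic C10 hydroxyl group, while the tertiary C4 hydroxyl group is too hindered to react.

Step 13
Reactants: 22 triester
Product: 23 target, (3S,3aS,4R,8R,8aR)-3-hydroxy-3-isopropyl-6,8a-dimethyl-8-[(3-methylbutanoyl)oxy]-1,2,3,3a,4,5,8,8a-octahydroazulen-4-yl 4-hydroxybenzoate
Conditions: K2CO3 (cat.), MeOH, 0 °C, short contact
Reagents that add atoms: none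
Why: Base-catalysed transesterification cleaves the aryl acetate much faster than the two alkyl esters because phenoxide is the far better leaving group, and no stereocentre is touched.

Compound list
1 | (R)-5-methylcyclohex-2-en-1-one | C[C@H]1CC(=O)C=CC1 | starting material
2 | (R)-2-iodo-5-methylcyclohex-2-en-1-one | C[C@H]1CC(=O)C(I)=CC1 | intermediate
3 | ethynyltrimethylsilane | C#C[Si](C)(C)C | starting material
4 | (R)-5-methyl-2-[(trimethylsilyl)ethynyl]cyclohex-2-en-1-one | C[C@H]1CC(=O)C(C#C[Si](C)(C)C)=CC1 | intermediate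
5 | (2S,3R,5R)-5-methyl-3-(4,4,5,5-tetramethyl-1,3,2-dioxaborolan-2-yl)-2-[(trimethylsilyl)ethynyl]cyclohexan-1-one | C[C@H]1CC(=O)[C@H](C#C[Si](C)(C)C)[C@H](B2OC(C)(C)C(C)(C)O2)C1 | intermediate
6 | (2R,3R,5R)-3-hydroxy-5-methyl-2-[(trimethylsilyl)ethynyl]cyclohexan-1-one | C[C@H]1CC(=O)[C@H](C#C[Si](C)(C)C)[C@H](O)C1 | intermediate
7 | isopropenylmagnesium bromide | CC(=C)[Mg]Br | starting material
8 | (1S,2R,3R,5R)-5-methyl-1-(prop-1-en-2-yl)-2-[(trimethylsilyl)ethynyl]cyclohexane-1,3-diol | C[C@H]1C[C@@](O)(C(C)=C)[C@H](C#C[Si](C)(C)C)[C@H](O)C1 | intermediate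
9 | (1S,2R,3R,5R)-2-ethynyl-5-methyl-1-(prop-1-en-2-yl)cyclohexane-1,3-diol | C[C@H]1C[C@@](O)(C(C)=C)[C@H](C#C)[C@H](O)C1 | intermediate
10 | 9-ethynyl-3,3-diisopropyl-7-methyl-1-(prop-1-en-2-yl)-2,4-dioxa-3-silabicyclo[3.3.1]nonane (stereocentres as in 9) | C[C@H]1C[C@]2(C(C)=C)O[Si](C(C)C)(C(C)C)O[C@H](C1)[C@H]2C#C | intermediate
11 | C6 O-[diisopropyl(succinimido)silyl] ether of 12 | C[C@H]1CC(=O)[C@]2(C)CC=C(I)[C@@H]2[C@H](O[Si](C(C)C)(C(C)C)N2C(=O)CCC2=O)C1 | intermediate
12 | (3aS,4R,6R,8aR)-4-hydroxy-3-iodo-6,8a-dimethyl-3a,4,5,6,7,8a-hexahydroazulen-8(1H)-one (1β-CH3, 5β-H, 6α-OH, 8β-CH3) | C[C@H]1CC(=O)[C@]2(C)CC=C(I)[C@@H]2[C@H](O)C1 | intermediate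
13 | 4-acetoxybenzoic acid | CC(=O)Oc1ccc(cc1)C(=O)O | starting material
14 | (3aS,4R,6R,8aR)-3-iodo-6,8a-dimethyl-8-oxo-1,3a,4,5,6,7,8,8a-octahydroazulen-4-yl 4-acetoxybenzoate | C[C@H]1CC(=O)[C@]2(C)CC=C(I)[C@@H]2[C@H](OC(=O)c2ccc(OC(C)=O)cc2)C1 | intermediate
15 | isopropylzinc bromide | CC(C)[Zn]Br | starting material
16 | (3aS,4R,6R,8aR)-3-isopropyl-6,8a-dimethyl-8-oxo-1,3a,4,5,6,7,8,8a-octahydroazulen-4-yl 4-acetoxybenzoate | C[C@H]1CC(=O)[C@]2(C)CC=C(C(C)C)[C@@H]2[C@H](OC(=O)c2ccc(OC(C)=O)cc2)C1 | intermediate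
17 | C4 β-hydroperoxide corresponding to 18 | C[C@H]1CC(=O)[C@]2(C)CC[C@](OO)(C(C)C)[C@@H]2[C@H](OC(=O)c2ccc(OC(C)=O)cc2)C1 | intermediate
18 | (3S,3aS,4R,6R,8aR)-3-hydroxy-3-isopropyl-6,8a-dimethyl-8-oxodecahydroazulen-4-yl 4-acetoxybenzoate | C[C@H]1CC(=O)[C@]2(C)CC[C@](O)(C(C)C)[C@@H]2[C@H](OC(=O)c2ccc(OC(C)=O)cc2)C1 | intermediate
19 | (3S,3aS,4R,8aR)-3-hydroxy-3-isopropyl-6,8a-dimethyl-8-oxo-1,2,3,3a,4,5,8,8a-octahydroazulen-4-yl 4-acetoxybenzoate | CC1=CC(=O)[C@]2(C)CC[C@](O)(C(C)C)[C@@H]2[C@H](OC(=O)c2ccc(OC(C)=O)cc2)C1 | intermediate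
20 | (3S,3aS,4R,8R,8aR)-3,8-dihydroxy-3-isopropyl-6,8a-dimethyl-1,2,3,3a,4,5,8,8a-octahydroazulen-4-yl 4-acetoxybenzoate | CC1=C[C@@H](O)[C@]2(C)CC[C@](O)(C(C)C)[C@@H]2[C@H](OC(=O)c2ccc(OC(C)=O)cc2)C1 | intermediate
21 | isovaleric anhydride | CC(C)CC(=O)OC(=O)CC(C)C | starting material
22 | (3S,3aS,4R,8R,8aR)-3-hydroxy-3-isopropyl-6,8a-dimethyl-8-[(3-methylbutanoyl)oxy]-1,2,3,3a,4,5,8,8a-octahydroazulen-4-yl 4-acetoxybenzoate | CC1=C[C@@H](OC(=O)CC(C)C)[C@]2(C)CC[C@](O)(C(C)C)[C@@H]2[C@H](OC(=O)c2ccc(OC(C)=O)cc2)C1 | intermediate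
23 | (3S,3aS,4R,8R,8aR)-3-hydroxy-3-isopropyl-6,8a-dimethyl-8-[(3-methylbutanoyl)oxy]-1,2,3,3a,4,5,8,8a-octahydroazulen-4-yl 4-hydroxybenzoate | CC1=C[C@@H](OC(=O)CC(C)C)[C@]2(C)CC[C@](O)(C(C)C)[C@@H]2[C@H](OC(=O)c2ccc(O)cc2)C1 | target

Total step count: 13. Longest linear sequence: 13.

Steps most likely to fail

1. Step 6.
- What may go wrong: iodination of the terminal alkyne or of the isopropenyl group before cyclisation, protodeauration before iodine transfer, or a hydride shift that outruns the pinacol shift.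
- Fallback: it sets out from 9, comes back at 12, and separates ring enlargement from ring closure.
  - Selective silylation of the secondary hydroxyl group (TBSOTf, 2,6-lutidine, −78 °C) gives the C6 TBS ether F1.
  - NIS alone then triggers an iodonium-induced semipinacol ring expansion of the tertiary allylic alcohol, C5 again moving from C10 to C1. This gives the iodomethyl cycloheptanone F2.
  - Gold-catalysed Markovnikov hydration of the alkyne gives the methyl ketone F3.
  - The kinetic potassium enolate of F3 closes the five-membered ring by 5-exo-tet alkylation to the cis-fused diketone F4.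
  - The less shielded cyclopentanone carbonyl is condensed with hydrazine to the hydrazone F5.
  - I2 and a guanidine base (Barton vinyl iodide synthesis) give the silyl-protected vinyl iodide F6.
  - HF·pyridine then gives 12.

2. Step 3.
- What may go wrong: epimerisation at C5, drift of the α-alkynyl ketone to the allenyl ketone under the basic copper conditions, or competing borylcupration of the alkyne.
- Fallback: it sets out from 4, comes back at 8, and keeps C5 quaternary until the ketone is gone.
  - Nucleophilic epoxidation (H2O2, NaOH, MeOH) anti to the C8 methyl group gives the epoxy ketone F7.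
  - Isopropenylmagnesium bromide with LaCl3·2LiCl adds anti to the epoxide oxygen and gives the epoxy alcohol F8.
  - Cp2TiCl with water or 1,4-cyclohexadiene opens the epoxide reductively at the tertiary propargylic C5–O bond. The radical should take up hydrogen from the face opposite to the two axial oxygens, which gives 8 with a C5 centre that can no longer epimerise.

3. Step 11.
- What may go wrong: poor facial selectivity if the concave α face resists the catalyst-bound borane, or slow reduction of the neopentyl ketone.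
- Fallback: it sets out from 19, comes back at 22, and uses the substrate bias instead of fighting it.
  - Luche reduction (NaBH4, CeCl3, MeOH) from the convex face gives the 10α-alcohol F9.
  - A Mitsunobu reaction with isovaleric acid (PPh3, DIAD) inverts C10 and installs the ester in the same operation, so that step 12 is not needed.

Further compounds
F1 | step 6 | C6 tert-butyldimethylsilyl ether of 9 | C[C@H]1C[C@@](O)(C(C)=C)[C@H](C#C)[C@H](O[Si](C)(C)C(C)(C)C)C1
F2 | step 6 | 3-ethynyl-2-(iodomethyl)-2,6-dimethyl-4-(TBS-oxy)cycloheptan-1-one (1β-CH3, 5β-H, 6α-OTBS, 8β-CH3) | C[C@H]1CC(=O)[C@](C)(CI)[C@H](C#C)[C@H](O[Si](C)(C)C(C)(C)C)C1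
F3 | step 6 | 3-acetyl analogue of F2 | C[C@H]1CC(=O)[C@](C)(CI)[C@H](C(C)=O)[C@H](O[Si](C)(C)C(C)(C)C)C1
F4 | step 6 | cis-fused 6α-(TBS-oxy)-1β,8β-dimethylhydroazulene-4,10-dione | C[C@H]1CC(=O)[C@]2(C)CCC(=O)[C@@H]2[C@H](O[Si](C)(C)C(C)(C)C)C1
F5 | step 6 | C4 hydrazone of F4 | C[C@H]1CC(=O)[C@]2(C)CCC(=NN)[C@@H]2[C@H](O[Si](C)(C)C(C)(C)C)C1
F6 | step 6 | C6 tert-butyldimethylsilyl ether of 12 | C[C@H]1CC(=O)[C@]2(C)CC=C(I)[C@@H]2[C@H](O[Si](C)(C)C(C)(C)C)C1
F7 | step 3 | 2,3-epoxy-5-methyl-2-[(trimethylsilyl)ethynyl]cyclohexan-1-one (epoxide trans to the methyl group) | C[C@H]1CC(=O)[C@]2(C#C[Si](C)(C)C)O[C@@H]2C1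
F8 | step 3 | 2,3-epoxy-5-methyl-1-(prop-1-en-2-yl)-2-[(trimethylsilyl)ethynyl]cyclohexan-1-ol (hydroxyl group cis to the epoxide) | C[C@H]1C[C@@](O)(C(C)=C)[C@]2(C#C[Si](C)(C)C)O[C@@H]2C1
F9 | step 11 | C10 epimer (10α-alcohol) of 20 | CC1=C[C@H](O)[C@]2(C)CC[C@](O)(C(C)C)[C@@H]2[C@H](OC(=O)c2ccc(OC(C)=O)cc2)C1
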